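**Plan**

1. Retrosynthesis: the alkyl C–O bond of the hydroxytyrosyl ester is cut first and the freed carboxylate is closed onto the oxygen of the C3 hydroxymethyl group (δ-lactone, ring A, absent from the target). Then C5=C6 and C4–C5 of the dihydropyran (ring B: O1, C2–C6) are cut; this removes C5 with its CO2CH3 as trimethyl phosphonoacetate, leaves C6 as a formate on O1 and C4 as the β-carbon of an unsaturated lactone. Ring A is cut at its C=C (metathesis) and its acrylate ester, and C2–C3 by an aldol.
2. Forward: Evans aldol → 2-vinyl-1,3-diol → primary acrylate, secondary formate → ring-closing metathesis to ring A → Michael/Horner–Wadsworth–Emmons annulation that closes ring B → hydroxide opening of ring A and O-alkylation of the carboxylate with dibenzyl hydroxytyrosyl bromide → hydrogenolysis.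
3. Stereochemistry: C2 and C3 come from the syn aldol under control of (S)-4-benzyloxazolidinone; C4 comes from anti addition to the half-chair of ring A.
4. Enabling feature: C5 of ring B carries only C4, C6 and CO2CH3. It is an acetate α-carbon lying between C4 (β to a carbonyl, its CH2C=O arm 1,6 to the C3–CH2–O oxygen) and C6 (formate level, on O1), so one phosphonoacetate carbon can be stitched between an enoate and an O-formyl group.

Key step: step 7

Remark: target numbering (O1, C2 bearing CH3, C3 bearing CH2OH, C4 bearing the acetate arm, C5 bearing CO2CH3, C6 the enol ether CH) is used for all intermediates; the target is read as (2R,3R,4S), that is 2,3-trans and 3,4-trans; compounds 1, 2, 4, 7, 9, 12 and 15 are assumed to be commercial.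

**Route**

Step 1
Reactants: 1 (S)-4-benzyl-1,3-oxazolidin-2-one; 2 (E)-but-2-enoyl chloride
Product: 3 (4S)-4-benzyl-3-[(2E)-but-2-enoyl]-1,3-oxazolidin-2-one
Conditions: n-BuLi, THF, −78 °C; then 2, −78 → 0 °C
Reagents that add atoms: none
Why: N-acylation of the lithiated oxazolidinone by the acid chloride (standard imide formation); no stereocenter is formed.

Step 2
Reactants: 3 (4S)-4-benzyl-3-[(2E)-but-2-enoyl]-1,3-oxazolidin-2-one; 4 acetaldehyde
Product: 5 (4S)-4-benzyl-3-[(2S,3R)-2-ethenyl-3-hydroxybutanoyl]-1,3-oxazolidin-2-one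
Conditions: Bu2BOTf, Et3N, CH2Cl2, −78 → 0 °C; then 4, −78 → 0 °C; pH 7 buffer, MeOH, H2O2, 0 °C
Reagents that add atoms: none
Why: Evans syn aldol, in which γ-deprotonation gives the (Z)-boron dienolate that reacts at its α-carbon through a closed Zimmerman–Traxler chair on the face away from the benzyl group of the dipole-opposed auxiliary, which should set C2 and C3 together as the syn adduct.

Step 3
Reactants: 5 (4S)-4-benzyl-3-[(2S,3R)-2-ethenyl-3-hydroxybutanoyl]-1,3-oxazolidin-2-one
Product: 6 (2R,3R)-2-ethenylbutane-1,3-diol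
Conditions: LiBH4, MeOH (1 equiv), THF, 0 °C
Reagents that add atoms: none
Why: Reductive cleavage of the N-acyl oxazolidinone by hydride attack at the exocyclic carbonyl should give the primary alcohol and return auxiliary 1 without touching C2 or C3.

Step 4
Reactants: 6 (2R,3R)-2-ethenylbutane-1,3-diol; 7 prop-2-enoyl chloride
Product: 8 (2R,3R)-2-ethenyl-3-hydroxybutyl prop-2-enoate
Conditions: 7 (1.05 equiv), 2,4,6-collidine, CH2Cl2, −78 °C
Reagents that add atoms: none
Why: Kinetically selective O-acylation of the primary over the secondary hydroxyl with one equivalent of acid chloride and a hindered pyridine base at low temperature.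

Step 5
Reactants: 8 (2R,3R)-2-ethenyl-3-hydroxybutyl prop-2-enoate; 9 formic acid
Product: 10 (2R,3R)-2-ethenyl-3-(formyloxy)butyl prop-2-enoate
Conditions: 9, DCC, DMAP (cat.), CH2Cl2, 0 °C → rt
Reagents that add atoms: none
Why: Carbodiimide-mediated (Steglich-type) formylation of the secondary alcohol, which places the future C6 on O1 with retention at C2 because the C–O bond is not touched.

Step 6
Reactants: 10 (2R,3R)-2-ethenyl-3-(formyloxy)butyl prop-2-enoate
Product: 11 (5R)-5-[(1R)-1-(formyloxy)ethyl]-5,6-dihydro-2H-pyran-2-one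
Conditions: second-generation Grubbs catalyst (H2IMes)(PCy3)Cl2Ru=CHPh (5 mol %), CH2Cl2 (5 mM), 40 °C
Reagents that add atoms: none
Why: Ring-closing metathesis of the acrylate of a homoallylic alcohol should give the six-membered α,β-unsaturated lactone (ring A) with loss of ethene, leaving formate and stereocenters untouched.

Step 7
Reactants: 11 (5R)-5-[(1R)-1-(formyloxy)ethyl]-5,6-dihydro-2H-pyran-2-one; 12 trimethyl phosphonoacetate
Product: 14 methyl (1R,4aS,8aR)-1-methyl-6-oxo-4a,5,8,8a-tetrahydro-1H,6H-pyrano[3,4-c]pyran-4-carboxylate, via phosphonate Michael adduct 13 (not isolated)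
Conditions: 12 (1.1 equiv), NaH (1.1 equiv), THF, 0 °C; then 11, 0 °C → rt
Reagents that add atoms: none
Why: Proposed new method: sodium trimethyl phosphonoacetate should add 1,4 to C4 of the unsaturated lactone 11, proton transfer from the new doubly activated C5–H to the lactone enolate gives the phosphonate carbanion of 13, this carbon attacks the formate carbon C6 held on O1, and the cis β-oxido phosphonate collapses through its oxaphosphetane with loss of dimethyl phosphate, so that ring B is closed by the C5–C6 bond as the C5=C6 enol ether. The closest known reaction types are the Michael/Horner–Wadsworth–Emmons annulations of phosphonoacetates with enones and enals and the Wittig olefination of formate esters by ester-stabilised ylides to β-alkoxyacrylates; the new element is an intramolecular Horner–Wadsworth–Emmons olefination of a formate carbonyl. If the tetrahedral adduct instead expels the O1 alkoxide, that alkoxide can re-add to the resulting non-enolisable α-formyl phosphonoacetate and regenerate the same oxido phosphonate, so both branches should drain into the irreversible phosphate elimination. The ring closes 6-exo-trig at the formyl carbon; C4, the only new stereocenter that survives, is set by axial attack on the half-chair lactone anti to the side chain at C3 (4,5-trans lactone, hence a trans-fused bicycle from two equatorial arms), and the stereocenter at C5 of 13 is erased by the elimination. The step needs conjugate addition to outrun formyl transfer from the formate to the phosphonoacetate anion, which the good acceptor ability of the dihydropyranone and the reversible addition of a stabilised carbanion to a formate should secure, and it needs closure from C5 only, which is secured because C5–H is by far the most acidic C–H of 13 and the lactone α-carbon could reach the formate only through a bridged arrangement with a bridgehead double bond.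

Step 8
Reactants: 15 2-(3,4-dihydroxyphenyl)ethan-1-ol (hydroxytyrosol)
Product: 16 2-[3,4-bis(benzyloxy)phenyl]ethan-1-ol
Conditions: BnBr (2.2 equiv), K2CO3, acetone, reflux
Reagents that add atoms: benzyl bromide, BrCc1ccccc1
Why: Williamson etherification selective for the two phenols, since K2CO3 ionises the phenols and leaves the aliphatic alcohol un-ionised.

Step 9
Reactants: 16 2-[3,4-bis(benzyloxy)phenyl]ethan-1-ol
Product: 17 1,2-bis(benzyloxy)-4-(2-bromoethyl)benzene
Conditions: CBr4, PPh3, CH2Cl2, 0 °C
Reagents that add atoms: carbon tetrabromide, BrC(Br)(Br)Br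
Why: Appel bromination of the primary alcohol by SN2 displacement of the alkoxyphosphonium ion.

Step 10
Reactants: 14 methyl (1R,4aS,8aR)-1-methyl-6-oxo-4a,5,8,8a-tetrahydro-1H,6H-pyrano[3,4-c]pyran-4-carboxylate; 17 1,2-bis(benzyloxy)-4-(2-bromoethyl)benzene
Product: 19 2-[3,4-bis(benzyloxy)phenyl]ethyl 2-[(2R,3R,4S)-3-(hydroxymethyl)-5-(methoxycarbonyl)-2-methyl-3,4-dihydro-2H-pyran-4-yl]acetate, via cesium hydroxy carboxylate 18 (not isolated)
Conditions: CsOH·H2O (1.0 equiv), THF/H2O, 0 °C; evaporate; 17, DMF, rt
Reagents that add atoms: cesium hydroxide, [Cs+].[OH-]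
Why: Chemoselective saponification of the δ-lactone (far more electrophilic than the vinylogous carbonate methyl ester) followed by SN2 O-alkylation of the cesium carboxylate builds the ester at its alkyl–O bond, so the freed C3 hydroxymethyl group needs no protection and no stereocenter is touched.

Step 11
Reactants: 19 2-[3,4-bis(benzyloxy)phenyl]ethyl 2-[(2R,3R,4S)-3-(hydroxymethyl)-5-(methoxycarbonyl)-2-methyl-3,4-dihydro-2H-pyran-4-yl]acetate
Product: 20 2-(3,4-dihydroxyphenyl)ethyl 2-[(2R,3R,4S)-3-(hydroxymethyl)-5-(methoxycarbonyl)-2-methyl-3,4-dihydro-2H-pyran-4-yl]acetate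
Conditions: H2 (1 atm), Pd/C (10 %), EtOAc, rt
Reagents that add atoms: none
Why: Hydrogenolysis of the two aryl benzyl ethers under neutral conditions, which the trisubstituted push–pull enol ether ester and the δ-hydroxy ester are expected to survive.

**Compound list**

1 | (S)-4-benzyl-1,3-oxazolidin-2-one | O=C1N[C@@H](Cc2ccccc2)CO1 | starting material
2 | (E)-but-2-enoyl chloride | C/C=C/C(=O)Cl | starting material
3 | (4S)-4-benzyl-3-[(2E)-but-2-enoyl]-1,3-oxazolidin-2-one | C/C=C/C(=O)N1[C@@H](Cc2ccccc2)COC1=O | intermediate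
4 | acetaldehyde | CC=O | starting material
5 | (4S)-4-benzyl-3-[(2S,3R)-2-ethenyl-3-hydroxybutanoyl]-1,3-oxazolidin-2-one | C[C@@H](O)[C@H](C=C)C(=O)N1[C@@H](Cc2ccccc2)COC1=O | intermediate
6 | (2R,3R)-2-ethenylbutane-1,3-diol | C[C@@H](O)[C@H](C=C)CO | intermediate
7 | prop-2-enoyl chloride | C=CC(=O)Cl | starting material
8 | (2R,3R)-2-ethenyl-3-hydroxybutyl prop-2-enoate | C[C@@H](O)[C@H](C=C)COC(=O)C=C | intermediate
9 | formic acid | O=CO | starting material
10 | (2R,3R)-2-ethenyl-3-(formyloxy)butyl prop-2-enoate | C[C@@H](OC=O)[C@H](C=C)COC(=O)C=C | intermediate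
11 | (5R)-5-[(1R)-1-(formyloxy)ethyl]-5,6-dihydro-2H-pyran-2-one | C[C@@H](OC=O)[C@@H]1C=CC(=O)OC1 | intermediate
12 | trimethyl phosphonoacetate | COC(=O)CP(=O)(OC)OC | starting material
13 | methyl 2-(dimethoxyphosphoryl)-2-[(3R,4S)-3-[(1R)-1-(formyloxy)ethyl]-6-oxooxan-4-yl]acetate (both configurations at the phosphonate carbon) | C[C@@H](OC=O)[C@H]1COC(=O)C[C@@H]1C(C(=O)OC)P(=O)(OC)OC | intermediate
14 | methyl (1R,4aS,8aR)-1-methyl-6-oxo-4a,5,8,8a-tetrahydro-1H,6H-pyrano[3,4-c]pyran-4-carboxylate (trans-fused; ring B of the target with the C3–CH2–O oxygen and the C4 acetic arm joined as a δ-lactone) | COC(=O)C1=CO[C@H](C)[C@H]2COC(=O)C[C@H]12 | intermediate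
15 | 2-(3,4-dihydroxyphenyl)ethan-1-ol (hydroxytyrosol) | OCCc1ccc(O)c(O)c1 | starting material
16 | 2-[3,4-bis(benzyloxy)phenyl]ethan-1-ol | OCCc1ccc(OCc2ccccc2)c(OCc2ccccc2)c1 | intermediate
17 | 1,2-bis(benzyloxy)-4-(2-bromoethyl)benzene | BrCCc1ccc(OCc2ccccc2)c(OCc2ccccc2)c1 | intermediate
18 | cesium 2-[(2R,3R,4S)-3-(hydroxymethyl)-5-(methoxycarbonyl)-2-methyl-3,4-dihydro-2H-pyran-4-yl]acetate | COC(=O)C1=CO[C@H](C)[C@@H](CO)[C@@H]1CC(=O)[O-].[Cs+] | intermediate
19 | 2-[3,4-bis(benzyloxy)phenyl]ethyl 2-[(2R,3R,4S)-3-(hydroxymethyl)-5-(methoxycarbonyl)-2-methyl-3,4-dihydro-2H-pyran-4-yl]acetate | COC(=O)C1=CO[C@H](C)[C@@H](CO)[C@@H]1CC(=O)OCCc1ccc(OCc2ccccc2)c(OCc2ccccc2)c1 | intermediate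
20 | 2-(3,4-dihydroxyphenyl)ethyl 2-[(2R,3R,4S)-3-(hydroxymethyl)-5-(methoxycarbonyl)-2-methyl-3,4-dihydro-2H-pyran-4-yl]acetate | COC(=O)C1=CO[C@H](C)[C@@H](CO)[C@@H]1CC(=O)OCCc1ccc(O)c(O)c1 | target

**Step count and risks**

Total steps: 11. Longest linear sequence: 9 steps (steps 1–7, 10 and 11); steps 8 and 9 form a two-step side branch.

Steps most likely to fail:

1. Step 7. The formate may transfer its formyl group to the phosphonoacetate anion before conjugate addition occurs. The cyclised adduct may lose the O1 alkoxide and translactonise instead of eliminating phosphate. The side chain may be lost by vinylogous elimination through the lactone dienolate. The fallback uses known chemistry, sets out from 8 and comes back at 14. The secondary alcohol of 8 is silylated (Et3SiCl, imidazole) to the triethylsilyl ether F1. Ring-closing metathesis with the same second-generation Grubbs catalyst gives the silyl-protected unsaturated lactone F2. The lithium enolate of methyl 3,3-dimethoxypropanoate (lithium diisopropylamide LiN(i-Pr)2, THF, −78 °C) is added 1,4, anti to the side chain, to give the trans Michael adduct F3, which already carries C5 with its ester and C6 as a dimethyl acetal. Aqueous HCl in THF removes the silyl group to give the hydroxy acetal F4 (not isolated). Warming with pyridinium p-toluenesulfonate in toluene closes ring B by transacetalisation at O1–C6 and eliminates methanol to the β-alkoxyacrylate 14.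

2. Step 10. The O-alkylation of the carboxylate may be slow against E2 elimination of the phenethyl bromide, and the δ-hydroxy ester may re-close to lactone 14 during the reaction or purification. The fallback sets out from 14 and comes back at 19. After the same CsOH opening to 18, both the hydroxyl and the carboxylate are silylated (t-BuMe2SiCl, imidazole, DMF) to the bis-silyl compound F5 (not isolated). Its silyl ester is cleaved on aqueous K2CO3 work-up to the silyloxy acid F6. Steglich esterification of F6 with alcohol 16 (EDC·HCl, DMAP, CH2Cl2) gives the silyl-protected ester F7, and HF·pyridine in THF/pyridine at 0 °C frees the hydroxymethyl group to give 19.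

3. Step 11. The C5=C6 enol ether may be over-reduced, or slow debenzylation may allow lactonisation of the product on long exposure to the catalyst. The fallback sets out from 15, uses 18 from the main route and comes back at 20. Hydroxytyrosol 15 is allylated on both phenols (allyl bromide, K2CO3, acetone) to the diallyl ether alcohol F8, which is brominated (CBr4, PPh3) to the diallyl bromide F9. Cesium carboxylate 18 is alkylated with F9 in DMF to the diallyl-protected ester F10. The allyl groups are removed without hydrogen by Pd(PPh3)4 (zerovalent palladium) and morpholine in THF at rt to give 20.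

**Further compounds**

F1 | step 7 | (2R,3R)-2-ethenyl-3-[(triethylsilyl)oxy]butyl prop-2-enoate | C[C@@H](O[Si](CC)(CC)CC)[C@H](C=C)COC(=O)C=C
F2 | step 7 | (5R)-5-{(1R)-1-[(triethylsilyl)oxy]ethyl}-5,6-dihydro-2H-pyran-2-one | C[C@@H](O[Si](CC)(CC)CC)[C@@H]1C=CC(=O)OC1
F3 | step 7 | methyl 3,3-dimethoxy-2-[(3R,4S)-6-oxo-3-{(1R)-1-[(triethylsilyl)oxy]ethyl}oxan-4-yl]propanoate | C[C@@H](O[Si](CC)(CC)CC)[C@H]1COC(=O)C[C@@H]1C(C(OC)OC)C(=O)OC
F4 | step 7 | methyl 2-[(3R,4S)-3-[(1R)-1-hydroxyethyl]-6-oxooxan-4-yl]-3,3-dimethoxypropanoate | C[C@@H](O)[C@H]1COC(=O)C[C@@H]1C(C(OC)OC)C(=O)OC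
F5 | step 10 | tert-butyldimethylsilyl 2-[(2R,3R,4S)-3-{[(tert-butyldimethylsilyl)oxy]methyl}-5-(methoxycarbonyl)-2-methyl-3,4-dihydro-2H-pyran-4-yl]acetate | COC(=O)C1=CO[C@H](C)[C@@H](CO[Si](C)(C)C(C)(C)C)[C@@H]1CC(=O)O[Si](C)(C)C(C)(C)C
F6 | step 10 | 2-[(2R,3R,4S)-3-{[(tert-butyldimethylsilyl)oxy]methyl}-5-(methoxycarbonyl)-2-methyl-3,4-dihydro-2H-pyran-4-yl]acetic acid | COC(=O)C1=CO[C@H](C)[C@@H](CO[Si](C)(C)C(C)(C)C)[C@@H]1CC(=O)O
F7 | step 10 | 2-[3,4-bis(benzyloxy)phenyl]ethyl 2-[(2R,3R,4S)-3-{[(tert-butyldimethylsilyl)oxy]methyl}-5-(methoxycarbonyl)-2-methyl-3,4-dihydro-2H-pyran-4-yl]acetate | COC(=O)C1=CO[C@H](C)[C@@H](CO[Si](C)(C)C(C)(C)C)[C@@H]1CC(=O)OCCc1ccc(OCc2ccccc2)c(OCc2ccccc2)c1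
F8 | step 11 | 2-[3,4-bis(prop-2-en-1-yloxy)phenyl]ethan-1-ol | OCCc1ccc(OCC=C)c(OCC=C)c1
F9 | step 11 | 4-(2-bromoethyl)-1,2-bis(prop-2-en-1-yloxy)benzene | BrCCc1ccc(OCC=C)c(OCC=C)c1
F10 | step 11 | 2-[3,4-bis(prop-2-en-1-yloxy)phenyl]ethyl 2-[(2R,3R,4S)-3-(hydroxymethyl)-5-(methoxycarbonyl)-2-methyl-3,4-dihydro-2H-pyran-4-yl]acetate | COC(=O)C1=CO[C@H](C)[C@@H](CO)[C@@H]1CC(=O)OCCc1ccc(OCC=C)c(OCC=C)c1
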